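The numbers stand for no real mixture.

Late in the run the trap has had its time, but the questions here are put early, where capture agent takes spent carrier at 0.96 d⁻¹ as charged, slower than the exchange with salt takes it at 15 d⁻¹.

starting material 20 mM; salt in the second phase 3.00 equiv; capture agent 1.00 mM; spent carrier 15 mol%; volume of the second phase over the first 2.0

    spent carrier + salt in the second phase ⇌ fresh carrier + spent salt in the second phase (K1 = 0.13, k1 = 21 L mol⁻¹ h⁻¹)
    starting material + fresh carrier → product + spent carrier (k2 = 51 L mol⁻¹ h⁻¹)
    spent carrier + capture agent → trapped intermediate (k3 = 40 L mol⁻¹ h⁻¹)

* the form that holds most of the catalyst when 10% of the starting material are converted (trapped intermediate / fresh carrier / spent carrier)
* its share of the catalyst then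
* factor on the rate of making product when 10% of the starting material are converted if salt in the second phase is charged twice over
* factor on the rate when 10% of the starting material are converted if spent carrier is charged at 3 mol% instead

- in the second phase: salt in the second phase, spent salt in the second phase; everything else is in the first
- charges count per volume of the first phase; a concentration in a rate is the amount of a species over the volume of its own phase; every rate counts per litre of the first phase
- charge of starting material (flask): 20 mM

The catalyst works in a round. Spent carrier takes up salt from the second phase and becomes fresh carrier, and fresh carrier turns starting material into product and returns as spent carrier. The salt stands at 30.0 mM in its own phase, which gives the pseudo-first-order exchange rate above, while the product step runs at 24 d⁻¹ per fresh carrier as charged.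

Two chemists disagree about this flask. The first holds that exchange is the rate-limiting step, so that spent carrier is the resting state and doubled salt gives a factor of 2; her ground is that exchange is slower than the product step. The second holds that the product step limits, so that fresh carrier rests and salt does nothing; his ground is that the two rates differ by a factor of just 1.62, and that the product step loses speed as starting material goes.

My own reckoning joins these two ends. If the two flows of a steady round are equal, each form's amount goes inversely as its rate of leaving, so the spent share of the round, S, is the product-step rate over the sum of both rates 61.8%. S near one is her view and S near zero is his. Doubling the exchange rate then multiplies the rate of making product by two over two minus S, which is 1.45. This uses charges as they stand and the forward exchange alone.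

The forecast takes her side on the form: spent carrier at 61%, with “most of the catalyst sits as spent carrier”. It gives 1.53 for doubled salt, not her 2 and above my figure, and 0.17 for the smaller loading.

The flask gives spent carrier at 61.2%, a factor of 1.50 for doubled salt and 0.171 for the smaller loading. At that moment fresh carrier holds 32.4% of the catalyst and trapped intermediate 6.43%. The spent share of the round therefore reads 65.4%, and this S in the rule gives 1.49 for the doubled-salt flask, which stands at 1.50. For that doubled-salt flask as charged, S reckons to 44.7%, which puts less spent carrier than fresh carrier in the round, the form he holds to rest.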